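(The earlier runs and the new flask are calculated on assumed constants.)

The vessel is closed, stirred and of constant volume. The meeting had the flasks dawn, midnight and dusk to compare, with the birch and alder runs on the table.

the same everywhere: substrate 0.19 M

| run | partner | temperature | remark | time |
|---|---|---|---|---|
| birch | 0.35 M | 35 °C | run made earlier |  |
| alder | 0.54 M | 46 °C | run made earlier |  |
| dawn | 0.247 M |  | at 30 °C until 25 min, from then on at 50 °C | 2.0 h |
| midnight | 0.247 M | 30 °C |  | 2.0 h |
| dusk | 0.247 M | 50 °C |  | 2.0 h |

| run | time / min | target / % | side product A / % | over-reaction product / % |
|---|---|---|---|---|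
| birch | 10.0 | 0.5 | 0.7 | 0 |
| birch | 15.0 | 2.4 | 1.3 | 0 |
| birch | 20.0 | 3.6 | 1.1 | 0 |
| birch | 30.0 | 1.9 | 0 | 0.9 |
| birch | 50.0 | 6.5 | 0 | 0 |
| birch | 80.0 | 7.4 | 2.0 | 0.7 |
| birch | 120 | 7.0 | 4.9 | 1.0 |
| alder | 6.00 | 3.7 | 0.9 | 0.9 |
| alder | 15.0 | 5.0 | 1.1 | 0 |
| alder | 25.0 | 7.1 | 1.4 | 0.9 |
| alder | 40.0 | 10.4 | 5.0 | 0 |
| alder | 50.0 | 15.3 | 5.9 | 2.1 |

(scatter of a reading: 1 percentage point)

- in percentages every species weighs as the substrate in it: one side product A counts as two
- the earlier runs were read with a standard deviation of 1 percentage point
- steps that have been proposed: substrate + partner <-> target + by-product; substrate + target -> side product A; partner + target -> over-reaction product; substrate + by-product -> side product B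

* the flask with the highest share of target in all that became target or side product A or over-reaction product or side product B ("all alike" if they lie within 1.5 percentage points) (dawn / midnight / dusk / all alike)
* share of target in all that became target or side product A or over-reaction product or side product B, dawn
* share of target in all that became target or side product A or over-reaction product or side product B, midnight
* share of target in all that became target or side product A or over-reaction product or side product B, dusk

The analyst opened with the balance of substrate, the limiting reagent, charged at 0.19 M against 0.247 M of partner. She said that side product A, as counted, holds one former target in each two units, so the target ever made is target plus half of side product A plus over-reaction product. At the last readings that came to 10.4% in the birch run and 20.3% in the alder run. Per unit of [partner] and of time, she said, alder made target 3.03 times as fast as birch, and she proposed to scale other temperatures by that factor.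

I argued that target is made in proportion to [substrate][partner] and lost in proportion to [substrate][target]. Substrate then cancels and target climbs towards a target ceiling, [partner] divided by σ, where σ is the selectivity factor of loss over formation. Early in a run, side product A should equal σ times charged [substrate] times the square of target made, over [partner]. That reads 8.27 from birch and 4.05 from alder.

The analyst objected that the birch value is twice the alder value and that each rests on a single reading. I took the mean, 6.16, as a reading and held it the same for dawn, midnight and dusk. For these charges the ceiling is 21.1% of the substrate charged.

Scaled to the asked time, target made is 4.46% at midnight and 33.4% at dusk. Dawn, counted by its time at each temperature, makes 27.4%. Letting target approach the ceiling exponentially, and leaving out side product B, over-reaction product and the fall of substrate and partner, I committed to 82.1% for midnight, 38.9% for dawn and 33.5% for dusk, with midnight highest.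

The forecast named midnight, with 34% for dawn, 71% for midnight, which is lower than my figure, and 29% for dusk, holding that “selectivity depends mainly on how far the reaction has gone”.

The flasks give midnight as highest, at 75.1%, against 38.1% for dawn and 33.9% for dusk.

    substrate + partner ⇌ target + by-product (K = 1.90, k = 1.60 × 10⁻⁴ M⁻¹ s⁻¹, Ea = 65.0 kJ mol⁻¹, ΔH = 6.00 kJ mol⁻¹)
    substrate + target → side product A (k = 9.80 × 10⁻⁴ M⁻¹ s⁻¹, Ea = 68.0 kJ mol⁻¹)
    partner + target → over-reaction product (k = 5.10 × 10⁻⁵ M⁻¹ s⁻¹, Ea = 80.0 kJ mol⁻¹)
    substrate + by-product → side product B (k = 6.40 × 10⁻⁴ M⁻¹ s⁻¹, Ea = 78.0 kJ mol⁻¹)
    (constants at 50 °C)

At 2.00 h midnight still holds 94% of its substrate and dusk 64%. Taken with the partner then standing, the ceiling for dusk at that time is 17.6%, and target stands at 12.2%. In dusk read at 5.00 h, partner is down to 71.3% of its own charge, the ceiling is 15.0%, and target stands at 13.3%.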